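**Assumption:** The target has no sp3 stereocentres. The only stereo-element is the (E)-enone, so "single enantiomer" is not an issue.

## Retrosynthesis
- Disconnect the enone C=C (Claisen–Schmidt/aldol condensation). This gives 2,4-dihydroxy-3,5-diprenylacetophenone (3) and 4-hydroxybenzaldehyde (4).
- Disconnect the two aryl C–prenyl bonds of 3 (C-alkylation). The precursor is commercial 2,4-dihydroxyacetophenone (1) and prenyl bromide (2).
- The positions between and ortho/para to the two phenoxides (C3, then C5) are the most nucleophilic. No ring is formed, because the benzene ring is already present.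

## Route

**Step 1**
Reactants: 1 (2,4-dihydroxyacetophenone), 2 (prenyl bromide, 1-bromo-3-methylbut-2-ene)
Product: 3 (1-[2,4-dihydroxy-3,5-bis(3-methylbut-2-en-1-yl)phenyl]ethan-1-one)
Conditions: 2 (2.5 equiv), KOH (5 equiv), H2O, 0 °C → rt, 16 h, N2; acidify to pH ~5 and separate from the mono-prenyl product by silica chromatography
Reagents that add atoms: prenyl bromide, CC(C)=CCBr
Why: In water the phenoxide oxygens are hydrogen-bonded, so C-alkylation (SN2 at the primary allylic bromide) beats O-alkylation. C3 (ortho to both O⁻) reacts first and C5 (ortho to 4-O⁻, para to 2-O⁻) second, and the linear prenyl group is retained. No stereocentre is formed.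

**Step 2**
Reactants: 3 (diprenyl acetophenone), 4 (4-hydroxybenzaldehyde)
Product: 5 (target, (E)-2′,4′,4-trihydroxy-3′,5′-diprenylchalcone)
Conditions: 4 (1.2 equiv), 50% aq. KOH (about 10 equiv), EtOH, rt, 48 h, N2; quench at 0 °C with 1 M HCl to pH ~4–5
Reagents that add atoms: none
Why: Claisen–Schmidt condensation proceeds through the ketone enolate, aldol addition and E1cB dehydration. The conjugated, thermodynamically favoured (E)-enone forms, which sets the alkene geometry. Excess base keeps all phenols deprotonated, so no protecting groups are needed. The prenyl alkenes are stable to base, and avoiding strong acid prevents cyclisation of the 2′-OH onto a prenyl group (chromane formation).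

## Checks
- **Structure match:** The aryl ring carries the acyl group at C1, OH at C2, prenyl at C3, OH at C4, prenyl at C5 and H at C6. The enone is attached to a 4-hydroxyphenyl group with E geometry. This matches the target SMILES.
- **Atom accounting:** 1 (C8H8O3) plus 2 C5H9 units, with loss of 2 HBr, gives 3 (C18H24O3). Then 3 plus 4 (C7H6O2), with loss of H2O, gives C25H28O4, which is the target formula.
- **Functional-group survival:** Base does not touch the prenyl alkenes. Phenols are free throughout, and the acidic quench is mild.
- **Stereochemistry:** The (E)-alkene is set in step 2 and nothing afterwards can change it.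

## Compound list
1 | 2,4-dihydroxyacetophenone | CC(=O)c1ccc(O)cc1O | starting material
2 | prenyl bromide (1-bromo-3-methylbut-2-ene) | CC(C)=CCBr | starting material
3 | 1-[2,4-dihydroxy-3,5-bis(3-methylbut-2-enyl)phenyl]ethanone | CC(=O)c1cc(CC=C(C)C)c(O)c(CC=C(C)C)c1O | intermediate
4 | 4-hydroxybenzaldehyde | O=Cc1ccc(O)cc1 | starting material
5 | (E)-1-[2,4-dihydroxy-3,5-bis(3-methylbut-2-enyl)phenyl]-3-(4-hydroxyphenyl)prop-2-en-1-one | CC(C)=CCc1cc(C(=O)/C=C/c2ccc(O)cc2)c(O)c(CC=C(C)C)c1O | target

**Total steps:** 2. **Longest linear sequence:** 2.

## Most likely failure points
There are only two steps, so the three risks are drawn from them.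

1. **Step 1, regioselectivity and yield.** The reaction may give a mixture of mono-, di- and O-prenylated products, or over-alkylation at C6. Fallback: use a directed route instead. Iodinate 1 at C3 and C5 with NIS, protect the phenols as MOM ethers, and couple with a prenyl-metal reagent (prenylzinc or prenyl-BPin, Pd or Ni catalysis). Then remove the MOM groups under mild conditions, for example MgBr2/Me2S or PPTS in MeOH. Alternatively, build the ring by Friedel–Crafts acylation (AcOH/BF3·OEt2) of pre-made 2,4-diprenylresorcinol.
2. **Step 2, conversion.** The polyphenolate ketone is a poor enolate source and 4-hydroxybenzaldehyde is a deactivated electrophile. Fallback: use 4-(MOM-oxy)benzaldehyde in the Claisen–Schmidt step, then remove the MOM group with a mild Lewis acid such as MgBr2 or with PPTS/MeOH, avoiding strong Brønsted acid.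
3. **Step 2, side reactions and isolation.** The 2′-hydroxychalcone can cyclise to the flavanone, or a prenyl group can cyclise to a chromane, during work-up or purification. Fallback: switch to a non-basic aldol condensation, such as a boron-mediated (BF3·OEt2) or piperidine/pyrrolidine-catalysed condensation of a bis-MOM-protected 3 with the aldehyde. Then remove the MOM groups under buffered, mild conditions and purify on neutral silica or Sephadex LH-20.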